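**Retrosynthetic overview**

1. Numbering: C1 lactone carbonyl, C2, C3 (H, peroxide O2), C4 (CH3, lactone O), C5 (CH2), C6 (CH3, peroxide O1), side chain C7–C16 with phenyl on C16. The strategy rests on the 1,2-dioxane ring O1–O2–C3–C4–C5–C6: the two fully substituted, methyl-bearing carbons C4 and C6 flank the C5 methylene, so a 2-substituted propene (C5, C6 and its methyl) can bridge a C4 ketone and the O1 end of a C3 hydroperoxide.
2. Endgame disconnections: C13=C14 (olefination of a C13 aldehyde with a cinnamyl phosphonate, chosen over a cinnamyl sulfone for E-selectivity), C7–C8 (alkane from alkyne by diimide), lactone C1–O bond (lactonization of the cis C4 hydroxyl onto the C1 methyl ester).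
3. Key disconnection: C4–C5 and O1–C6 in one operation, leading back to methyl (3R)-3-hydroperoxy-4-oxopentanoate and the TBDPS ether of 8-methylnon-8-en-6-yn-1-ol.
4. Precursors: the hydroperoxy ketone from methyl levulinate (silyl enol ether, singlet oxygen, enzymatic resolution); the enyne from hept-6-yn-1-ol and 2-bromopropene (Sonogashira coupling).
5. Ring order: 1,2-dioxane first (key step), γ-lactone second, then the side chain is completed.

Key step: step 6

Assumption: in step 5 the peroxidase is taken to reduce the (3S)-hydroperoxide faster, so that the (3R)-hydroperoxide is the recovered enantiomer; this sense would be checked on the recovered material before use, and the fallback for step 5 does not depend on it.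

**Route**

Step 1
Reactants: 1 hept-6-yn-1-ol
Product: 2 tert-butyl(hept-6-yn-1-yloxy)diphenylsilane
Conditions: TBDPSCl, imidazole, CH2Cl2, 0 °C to rt
Reagents that add atoms: tert-butyl(chloro)diphenylsilane, CC(C)(C)[Si](Cl)(c1ccccc1)c1ccccc1
Why: Imidazole-promoted silylation of a primary alcohol is routine, and the TBDPS ether is chosen because it is weakly Lewis basic and should withstand SnCl4 and the later acidic steps.

Step 2
Reactants: 2 tert-butyl(hept-6-yn-1-yloxy)diphenylsilane; 3 2-bromopropene
Product: 4 tert-butyl[(8-methylnon-8-en-6-yn-1-yl)oxy]diphenylsilane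
Conditions: Pd(PPh3)2Cl2 (2 mol%), CuI (4 mol%), Et3N, THF, rt
Reagents that add atoms: none
Why: Sonogashira coupling of a terminal alkyne with a vinyl bromide should give the conjugated 2-substituted enyne directly, with no alkene geometry to control because the alkene is 1,1-disubstituted.

Step 3
Reactants: 5 methyl levulinate (methyl 4-oxopentanoate)
Product: 6 methyl (3Z)-4-(trimethylsilyloxy)pent-3-enoate
Conditions: TMSCl, NaI, Et3N, MeCN, rt
Reagents that add atoms: chlorotrimethylsilane, C[Si](C)(C)Cl
Why: Silylation under equilibrating conditions (iodotrimethylsilane formed in the flask, amine base) should favour the more substituted C3–C4 silyl enol ether, and the hydroperoxide derived from any terminal regioisomer would be removed by chromatography after step 4.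

Step 4
Reactants: 6 methyl (3Z)-4-(trimethylsilyloxy)pent-3-enoate
Product: 8 racemic methyl 3-hydroperoxy-4-oxopentanoate, via silylperoxy ketone 7 (not isolated)
Conditions: O2, hν, tetraphenylporphyrin (cat.), CH2Cl2, −30 °C; then MeOH, 0 °C
Reagents that add atoms: oxygen, O=O
Why: Singlet oxygen should attack the nucleophilic C3 of the silyl enol ether in an ene-type reaction with shift of silicon to the distal oxygen (silatropic ene reaction), and methanolysis of the labile O–Si bond then frees the α-hydroperoxy ketone, with C3 formed racemic.

Step 5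
Reactants: 8 racemic methyl 3-hydroperoxy-4-oxopentanoate
Product: 9 methyl (3R)-3-hydroperoxy-4-oxopentanoate
Conditions: horseradish peroxidase, guaiacol, phosphate buffer (pH 6), 20 °C, stopped a little beyond half conversion
Reagents that add atoms: none
Why: Peroxidase-catalysed kinetic resolution of a secondary hydroperoxide, in which the enzyme reduces one enantiomer to the alcohol with guaiacol as electron donor and leaves the other, here taken to be the (3R)-hydroperoxide, which is separated from the hydroxy ketone by chromatography and carries the only stereochemical input of the route.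

Step 6
Reactants: 9 methyl (3R)-3-hydroperoxy-4-oxopentanoate; 4 tert-butyl[(8-methylnon-8-en-6-yn-1-yl)oxy]diphenylsilane
Product: 11 methyl [(3R,4R,6R)-6-[7-(tert-butyldiphenylsilyloxy)hept-1-yn-1-yl]-4-hydroxy-4,6-dimethyl-1,2-dioxan-3-yl]acetate, via propargylic cation 10 (not isolated)
Conditions: SnCl4 (1.1 equiv), 2,6-di-tert-butyl-4-methylpyridine (0.2 equiv), CH2Cl2, −78 °C, then 4 (1.5 equiv), −78 to −40 °C; aq. NaHCO3 quench
Reagents that add atoms: none
Why: Proposed new method: SnCl4 is expected to bind the ketone oxygen and the proximal peroxide oxygen O2 of 9 in a five-membered chelate, after which the CH2 terminus of the 1,1-disubstituted alkene of 4 adds to C4 (C4–C5 bond, Prins-type) to leave the tertiary alkynyl-stabilised cation 10 at C6, and the distal hydroperoxide oxygen O1 collapses on this cation (O1–C6 bond) while its proton passes to the C4 oxygen. The closest known reaction types are the chelation-controlled Prins and carbonyl-ene additions of 1,1-disubstituted alkenes to α-alkoxy ketones and the SnCl4-mediated [3+2] annulation of peroxycarbenium ions with alkenes, in which a peroxide oxygen likewise traps the cation left by the alkene; a [4+2] annulation of an α-hydroperoxy ketone has not been described. The 1,2-dioxane (O1–O2–C3–C4–C5–C6) closes by capture of the cation in a six-membered chair-like transition state, a 6-exo closure with respect to the propargyl π-system, which stays outside the ring. C4 is set by the chelate: the alkene attacks the ketone face opposite the CH2CO2Me arm on C3, which places the new hydroxyl cis to that arm (4R). C6 is set in the ring-closing chair, where the C3 arm and both methyl groups sit equatorial and the slim alkynyl group takes the axial site syn to the C4 oxygen (6R with the alkynyl substituent). The step needs activation of the ketone in preference to the ester, attack through the CH2 terminus and an untouched C3–H: the bidentate α-peroxy ketone site, the tertiary propargylic character of the cation and, for C3, the low temperature with no base other than the hindered pyridine are what secure them.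

Step 7
Reactants: 11 methyl [(3R,4R,6R)-6-[7-(tert-butyldiphenylsilyloxy)hept-1-yn-1-yl]-4-hydroxy-4,6-dimethyl-1,2-dioxan-3-yl]acetate
Product: 12 alkynyl peroxy lactone (3R,4R,6R)
Conditions: CSA (10 mol%), 4 Å molecular sieves, CH2Cl2, rt
Reagents that add atoms: none
Why: Acid-catalysed lactonization of a γ-hydroxy ester should close the cis-fused γ-lactone readily because the tertiary C4 hydroxyl and the C3 arm are cis on the dioxane, no stereocentre is touched, and any lactone already formed in step 6 converges here.

Step 8
Reactants: 12 alkynyl peroxy lactone (3R,4R,6R)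
Product: 14 saturated silyloxyheptyl peroxy lactone (3R,4R,6S), via cis-alkene 13 (not isolated)
Conditions: KO2CN=NCO2K (excess, in portions), AcOH, MeOH/CH2Cl2, 0 °C to rt
Reagents that add atoms: none
Why: Diimide reduction transfers hydrogen concertedly to the C–C multiple bond (alkyne to cis-alkene 13 to alkane) and should leave the O–O bond, the lactone and the silyl ether intact, so the C6 descriptor changes to S only because the substituent priorities change.

Step 9
Reactants: 14 saturated silyloxyheptyl peroxy lactone (3R,4R,6S)
Product: 15 hydroxyheptyl peroxy lactone (3R,4R,6S)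
Conditions: HF·pyridine, pyridine, THF, 0 °C to rt
Reagents that add atoms: none
Why: Fluoride cleavage of the silyl ether under buffered, non-basic conditions should avoid base-induced opening of the β-peroxy lactone (retro-oxa-Michael or Kornblum–DeLaMare pathways).

Step 10
Reactants: 15 hydroxyheptyl peroxy lactone (3R,4R,6S)
Product: 16 C13 aldehyde (3R,4R,6S)
Conditions: Dess–Martin periodinane, CH2Cl2, rt
Reagents that add atoms: none
Why: Dess–Martin oxidation takes a primary alcohol to the aldehyde under neutral to weakly acidic conditions, to which dialkyl peroxides and lactones are inert.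

Step 11
Reactants: 16 C13 aldehyde (3R,4R,6S); 17 diethyl [(2E)-3-phenylprop-2-en-1-yl]phosphonate
Product: 18 plakortolide Q (3R,4R,6S,13E,15E)
Conditions: 17 (1.3 equiv), NaN(SiMe3)2 (1.2 equiv), THF, −78 °C; then 16, −78 to 0 °C
Reagents that add atoms: none
Why: Horner–Wadsworth–Emmons olefination with the pre-formed allylic phosphonate anion, so that no free amide base meets the β-peroxy lactone, should give the new C13=C14 bond E through reversible addition and faster elimination of the threo adduct, while C15=C16 keeps the E geometry of the reagent.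

**Compound list**

1 | hept-6-yn-1-ol | C#CCCCCCO | starting material
2 | tert-butyl(hept-6-yn-1-yloxy)diphenylsilane | C#CCCCCCO[Si](c1ccccc1)(c1ccccc1)C(C)(C)C | intermediate
3 | 2-bromopropene | C=C(C)Br | starting material
4 | tert-butyl[(8-methylnon-8-en-6-yn-1-yl)oxy]diphenylsilane | C=C(C)C#CCCCCCO[Si](c1ccccc1)(c1ccccc1)C(C)(C)C | intermediate
5 | methyl levulinate (methyl 4-oxopentanoate) | CC(=O)CCC(=O)OC | starting material
6 | methyl (3Z)-4-(trimethylsilyloxy)pent-3-enoate | C/C(O[Si](C)(C)C)=C/CC(=O)OC | intermediate
7 | racemic methyl 4-oxo-3-(trimethylsilylperoxy)pentanoate | CC(=O)C(CC(=O)OC)OO[Si](C)(C)C | intermediate (not isolated)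
8 | racemic methyl 3-hydroperoxy-4-oxopentanoate | CC(=O)C(CC(=O)OC)OO | intermediate
9 | methyl (3R)-3-hydroperoxy-4-oxopentanoate | CC(=O)[C@@H](CC(=O)OC)OO | intermediate
10 | Prins adduct with C4–C5 formed, (3R,4R), tertiary propargylic cation at C6, drawn free of tin | CC(C)(C)[Si](OCCCCCC#C[C+](C)C[C@@](C)(O)[C@@H](CC(=O)OC)OO)(c1ccccc1)c1ccccc1 | intermediate (not isolated)
11 | methyl [(3R,4R,6R)-6-[7-(tert-butyldiphenylsilyloxy)hept-1-yn-1-yl]-4-hydroxy-4,6-dimethyl-1,2-dioxan-3-yl]acetate (C3: H and CH2CO2Me; C4: OH and CH3; C6: CH3 and alkynyl chain) | CC(C)(C)[Si](OCCCCCC#C[C@@]1(C)C[C@@](C)(O)[C@@H](CC(=O)OC)OO1)(c1ccccc1)c1ccccc1 | intermediate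
12 | alkynyl peroxy lactone: 1,2-dioxane cis-fused at C3–C4 to a γ-lactone (lactone O on C4, C2 on C3), CH3 on C4 and C6, 7-(tert-butyldiphenylsilyloxy)hept-1-ynyl on C6, (3R,4R,6R) | C[C@]1(C#CCCCCCO[Si](c2ccccc2)(c2ccccc2)C(C)(C)C)C[C@@]2(C)OC(=O)C[C@H]2OO1 | intermediate
13 | the same peroxy lactone with a (7Z)-7-(tert-butyldiphenylsilyloxy)hept-1-enyl group on C6, (3R,4R,6R) | C[C@]1(/C=C\CCCCCO[Si](c2ccccc2)(c2ccccc2)C(C)(C)C)C[C@@]2(C)OC(=O)C[C@H]2OO1 | intermediate (not isolated)
14 | the same peroxy lactone with a 7-(tert-butyldiphenylsilyloxy)heptyl group on C6, (3R,4R,6S) | C[C@]1(CCCCCCCO[Si](c2ccccc2)(c2ccccc2)C(C)(C)C)C[C@@]2(C)OC(=O)C[C@H]2OO1 | intermediate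
15 | the same peroxy lactone with a 7-hydroxyheptyl group on C6, (3R,4R,6S) | C[C@]1(CCCCCCCO)C[C@@]2(C)OC(=O)C[C@H]2OO1 | intermediate
16 | the same peroxy lactone with a 7-oxoheptyl group on C6 (C13 aldehyde), (3R,4R,6S) | C[C@]1(CCCCCCC=O)C[C@@]2(C)OC(=O)C[C@H]2OO1 | intermediate
17 | diethyl [(2E)-3-phenylprop-2-en-1-yl]phosphonate (diethyl cinnamylphosphonate) | CCOP(=O)(OCC)C/C=C/c1ccccc1 | starting material
18 | plakortolide Q, (3R,4R,6S,13E,15E) | C[C@]1(CCCCCC/C=C/C=C/c2ccccc2)C[C@@]2(C)OC(=O)C[C@H]2OO1 | target

**Step count**

Total step count: 11. Longest linear sequence: 9 steps (steps 3 to 11, from methyl levulinate).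

**Steps most likely to fail**

Step 6.
- What may go wrong: Lewis-acid-induced decomposition of the hydroperoxy ketone (Hock-type cleavage, dehydration to the 1,2-dione) and enolization at C3 with loss of configuration. The chelate may also lose out to binding at the ester (giving the other C4 epimer), the enyne may oligomerize, or the cation may lose a proton or take up chloride instead of the peroxide oxygen.
- Fallback (known reactions, the two bonds formed in separate steps): it sets out from 9 and comes back at 14. Purchased 7-bromoheptan-1-ol is silylated to tert-butyl(7-bromoheptyloxy)diphenylsilane F1. Its Grignard reagent is cross-coupled with purchased (2-bromoallyl)trimethylsilane (Ni(dppp)Cl2 cat., Kumada coupling) to the 2-substituted allylsilane F2.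
- Hosomi–Sakurai addition of F2 to 9 (SnCl4, CH2Cl2, −78 °C) should give the homoallylic tertiary alcohol hydroperoxide F3. Here the far more nucleophilic allylsilane keeps exposure to the Lewis acid short, and C4 is set by the same chelate.
- Intramolecular peroxymercuration (Hg(OAc)2, CH2Cl2) closes the 1,2-dioxane through O1–C6 to the acetoxymercuriomethyl dioxane F4. NaBH4 in aq. NaOH at 0 °C then replaces mercury by hydrogen, which turns the CH2Hg group into the C6 methyl.
- C6 is not controlled in this sequence, so the saturated hydroxy ester F5 would be separated by chromatography from its C6 epimer F6. F5 is lactonized under the conditions of step 7 to give 14, and step 8 is then not needed.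

Step 5.
- What may go wrong: slow turnover of this α-hydroperoxy ketone by the enzyme, poor discrimination between the enantiomers, or preferential consumption of the wanted (3R) enantiomer.
- Fallback: it sets out from 8 and comes back at 9. Racemic 8 would be separated without any reagent by preparative chromatography on a cellulose tris(3,5-dimethylphenylcarbamate) stationary phase (hexane/2-propanol). Both enantiomers are obtained, so the outcome no longer depends on the preference of an enzyme, and the (3R) enantiomer is assigned on an analytical sample.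

Step 11.
- What may go wrong: erosion of E-selectivity at C13=C14, attack through the γ-carbon of the allylic anion, or opening of the β-peroxy lactone by the excess of the fairly basic phosphonate anion.
- Fallback: it sets out from 16 and comes back at 18. Purchased (E)-cinnamyl bromide and 1-phenyl-1H-tetrazole-5-thiol (K2CO3, acetone) give the cinnamyl tetrazolyl sulfide F7. This is oxidized with H2O2 and (NH4)6Mo7O24·4H2O (cat.) in EtOH to the sulfone F8.
- KN(SiMe3)2 is added at −78 °C to a THF solution of F8 and 16 (Julia–Kocienski olefination in Barbier mode), so that the only anion present is the well-stabilised sulfonyl carbanion.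
- The reaction should give 18 together with its (13Z) isomer F9. The mixture is equilibrated to the E,E-diene 18 with a trace of I2 in CH2Cl2 in daylight.

**Further compounds**

F1 | step 6 | tert-butyl(7-bromoheptyloxy)diphenylsilane | BrCCCCCCCO[Si](c1ccccc1)(c1ccccc1)C(C)(C)C
F2 | step 6 | tert-butyl({8-[(trimethylsilyl)methyl]non-8-en-1-yl}oxy)diphenylsilane | C=C(C[Si](C)(C)C)CCCCCCCO[Si](c1ccccc1)(c1ccccc1)C(C)(C)C
F3 | step 6 | methyl (3R,4R)-13-(tert-butyldiphenylsilyloxy)-3-hydroperoxy-4-hydroxy-4-methyl-6-methylidenetridecanoate | CC(C)(C)[Si](OCCCCCCCC(=C)C[C@@](C)(O)[C@@H](CC(=O)OC)OO)(c1ccccc1)c1ccccc1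
F4 | step 6 | 1,2-dioxane hydroxy ester (3R,4R) with an acetoxymercuriomethyl group and the 7-(tert-butyldiphenylsilyloxy)heptyl chain on C6, both C6 epimers | CC(C)(C)[Si](OCCCCCCCC1(C[Hg]OC(C)=O)C[C@@](C)(O)[C@@H](CC(=O)OC)OO1)(c1ccccc1)c1ccccc1
F5 | step 6 | methyl [(3R,4R,6S)-6-[7-(tert-butyldiphenylsilyloxy)heptyl]-4-hydroxy-4,6-dimethyl-1,2-dioxan-3-yl]acetate | CC(C)(C)[Si](OCCCCCCC[C@@]1(C)C[C@@](C)(O)[C@@H](CC(=O)OC)OO1)(c1ccccc1)c1ccccc1
F6 | step 6 | methyl [(3R,4R,6R)-6-[7-(tert-butyldiphenylsilyloxy)heptyl]-4-hydroxy-4,6-dimethyl-1,2-dioxan-3-yl]acetate (C6 epimer of F5) | CC(C)(C)[Si](OCCCCCCC[C@]1(C)C[C@@](C)(O)[C@@H](CC(=O)OC)OO1)(c1ccccc1)c1ccccc1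
F0 | step 5 | none | none
F7 | step 11 | 1-phenyl-5-{[(2E)-3-phenylprop-2-en-1-yl]sulfanyl}-1H-tetrazole | c1ccc(cc1)/C=C/CSc1nnnn1-c1ccccc1
F8 | step 11 | 1-phenyl-5-{[(2E)-3-phenylprop-2-en-1-yl]sulfonyl}-1H-tetrazole | O=S(=O)(C/C=C/c1ccccc1)c1nnnn1-c1ccccc1
F9 | step 11 | (13Z,15E) isomer of plakortolide Q, (3R,4R,6S) | C[C@]1(CCCCCC/C=C\C=C\c2ccccc2)C[C@@]2(C)OC(=O)C[C@H]2OO1
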